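## Retrosynthetic overview

1. Target 40 ⇐ periodate unmasking of the C1 ketone and bis-angeloylation of diol 35 ⇐ OsO4 dihydroxylation (anti to the C7 silyloxy group) of alkene 34 ⇐ CBS reduction and C5 deoxygenation of enone 27.
2. Enone 27 (seven-membered ring, closed last) ⇐ β-elimination and intramolecular reductive aldol (C5–C6) of 22 ⇐ intermolecular aldol (C8–C9) of keto aldehyde 18 with the kinetic enolate of 3-methylbut-3-en-2-one 19.
3. Bicyclo[3.1.1]heptanone 16 (cyclobutane and six-membered ring formed together, first) ⇐ intramolecular vinylketene–alkene [2+2] of dienoyl chloride 14.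
4. Acid 13 ⇐ Cp2ZrCl2-catalysed carboalumination, Wittig olefination and Evans alkylation (C3 methyl stereocentre, the source of all asymmetry) from 1, 2 and 6.

Assumption: both esters are angelates ((2Z)-2-methylbut-2-enoates), as the SMILES encodes. Tricyclic compounds are numbered as longipinanes: C1 is the ketone carbon of the target, C3 is CHMe, C4/C5/C10/C11 form the cyclobutane, C6 is CMe2, C7–C9 are the oxygenated carbons.

## Route

Step 1
Reactants: 1 (S)-4-benzyl-3-propanoyl-1,3-oxazolidin-2-one; 2 3-bromoprop-1-yne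
Product: 4 (S)-4-benzyl-3-[(2R)-2-methylpent-4-ynoyl]-1,3-oxazolidin-2-one, via sodium Z-enolate 3 (not isolated)
Conditions: NaN(SiMe3)2, THF, −78 °C; then 2, −78 → −40 °C
Reagents that add atoms: none
Why: Evans asymmetric alkylation; the chelated Z-enolate is alkylated on the face opposite the benzyl group, which sets the (R)-methyl stereocentre that becomes C3.

Step 2
Reactants: 4 (S)-4-benzyl-3-[(2R)-2-methylpent-4-ynoyl]-1,3-oxazolidin-2-one
Product: 5 (2R)-2-methylpent-4-yn-1-ol
Conditions: LiBH4, Et2O/MeOH, 0 °C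
Reagents that add atoms: none
Why: Reductive cleavage of the N-acyl oxazolidinone gives the primary alcohol without touching the stereocentre or the alkyne.

Step 3
Reactants: 5 (2R)-2-methylpent-4-yn-1-ol; 6 ethyl 2-(triphenyl-λ5-phosphanylidene)propanoate
Product: 8 ethyl (2E,4R)-2,4-dimethylhept-2-en-6-ynoate, via (2R)-2-methylpent-4-ynal 7 (not isolated)
Conditions: Dess–Martin periodinane, NaHCO3, CH2Cl2, 0 °C → rt; then 6, rt
Reagents that add atoms: none
Why: Dess–Martin oxidation followed in the same flask by Wittig olefination with the stabilised ylide gives the E-trisubstituted enoate and avoids isolating the volatile, epimerisable aldehyde.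

Step 4
Reactants: 8 ethyl (2E,4R)-2,4-dimethylhept-2-en-6-ynoate
Product: 9 (2E,4R)-2,4-dimethylhept-2-en-6-yn-1-ol
Conditions: i-Bu2AlH, CH2Cl2, −78 °C
Reagents that add atoms: none
Why: 1,2-Reduction of the enoate by i-Bu2AlH gives the allylic alcohol and leaves the alkyne alone at low temperature.

Step 5
Reactants: 9 (2E,4R)-2,4-dimethylhept-2-en-6-yn-1-ol
Product: 10 tert-butyl{[(2E,4R)-2,4-dimethylhept-2-en-6-yn-1-yl]oxy}diphenylsilane
Conditions: t-BuPh2SiCl, imidazole, DMF, rt
Reagents that add atoms: tert-butyl(chloro)diphenylsilane, CC(C)(C)[Si](Cl)(c1ccccc1)c1ccccc1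
Why: Silyl ether protection with a group that survives Me3Al, hydroxide, HCl and hot Et3N.

Step 6
Reactants: 10 tert-butyl{[(2E,4R)-2,4-dimethylhept-2-en-6-yn-1-yl]oxy}diphenylsilane
Product: 12 ethyl (2E,5R,6E)-8-[(tert-butyldiphenylsilyl)oxy]-3,5,7-trimethylocta-2,6-dienoate, via alkenylalane 11 (not isolated)
Conditions: Me3Al, Cp2ZrCl2, CH2Cl2, 0 °C → rt; then ClCO2Et
Reagents that add atoms: trimethylaluminium, C[Al](C)C; ethyl chloroformate, CCOC(=O)Cl
Why: Negishi syn-carboalumination of the terminal alkyne and acylation of the alkenylalane with retention give the (E)-3-methyl-2-enoate with the methyl cis to the carbonyl.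

Step 7
Reactants: 12 ethyl (2E,5R,6E)-8-[(tert-butyldiphenylsilyl)oxy]-3,5,7-trimethylocta-2,6-dienoate
Product: 13 (2E,5R,6E)-8-[(tert-butyldiphenylsilyl)oxy]-3,5,7-trimethylocta-2,6-dienoic acid
Conditions: LiOH, THF/MeOH/H2O, 45 °C; HCl work-up
Reagents that add atoms: lithium hydroxide, [Li+].[OH-]
Why: Ester saponification; the hindered silyl ether and both alkenes are stable to hydroxide.

Step 8
Reactants: 13 (2E,5R,6E)-8-[(tert-butyldiphenylsilyl)oxy]-3,5,7-trimethylocta-2,6-dienoic acid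
Product: 14 (2E,5R,6E)-8-[(tert-butyldiphenylsilyl)oxy]-3,5,7-trimethylocta-2,6-dienoyl chloride
Conditions: (COCl)2, DMF (cat.), CH2Cl2, 0 °C → rt; evaporate, use crude
Reagents that add atoms: oxalyl chloride, ClC(=O)C(=O)Cl
Why: Acid chloride formation by Vilsmeier-type activation under conditions the silyl ether tolerates.

Step 9
Reactants: 14 (2E,5R,6E)-8-[(tert-butyldiphenylsilyl)oxy]-3,5,7-trimethylocta-2,6-dienoyl chloride
Product: 16 (1S,4R,5R,7R)-7-{[(tert-butyldiphenylsilyl)oxy]methyl}-4,7-dimethyl-2-methylidenebicyclo[3.1.1]heptan-6-one, via vinylketene 15 (not isolated)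
Conditions: Et3N, toluene, reflux, slow addition of 14 (0.01 M)
Reagents that add atoms: none
Why: Intramolecular ketene–alkene [2+2] cycloaddition (ketene carbonyl carbon to the less substituted alkene carbon) builds the cyclobutanone and six-membered ring at once; the E-alkene fixes methyl/silyloxymethyl at C7 stereospecifically and the existing methyl stereocentre selects the alkene face by minimising allylic 1,3-strain.

Step 10
Reactants: 16 (1S,4R,5R,7R)-7-{[(tert-butyldiphenylsilyl)oxy]methyl}-4,7-dimethyl-2-methylidenebicyclo[3.1.1]heptan-6-one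
Product: 17 (1S,4R,5R,7R)-7-(hydroxymethyl)-4,7-dimethyl-2-methylidenebicyclo[3.1.1]heptan-6-one
Conditions: HF·pyridine, pyridine, THF, 0 °C → rt
Reagents that add atoms: none
Why: Buffered fluoride desilylation avoids free alkoxide next to the strained cyclobutanone.

Step 11
Reactants: 17 (1S,4R,5R,7R)-7-(hydroxymethyl)-4,7-dimethyl-2-methylidenebicyclo[3.1.1]heptan-6-one
Product: 18 (1S,4R,5R,7R)-7-formyl-4,7-dimethyl-2-methylidenebicyclo[3.1.1]heptan-6-one
Conditions: Dess–Martin periodinane, NaHCO3, CH2Cl2, rt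
Reagents that add atoms: none
Why: Neutral Dess–Martin oxidation gives the non-enolisable neopentyl aldehyde.

Step 12
Reactants: 18 (1S,4R,5R,7R)-7-formyl-4,7-dimethyl-2-methylidenebicyclo[3.1.1]heptan-6-one; 19 3-methylbut-3-en-2-one
Product: 21 (1S,4R,5R,7R)-7-(1-hydroxy-4-methyl-3-oxopent-4-en-1-yl)-4,7-dimethyl-2-methylidenebicyclo[3.1.1]heptan-6-one (carbinol epimers), via lithium dienolate 20 (not isolated)
Conditions: LiN(i-Pr)2, THF, −78 °C; then 18, −78 °C; AcOH quench at −78 °C
Reagents that add atoms: none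
Why: Crossed aldol addition; the kinetic cross-conjugated enolate attacks the aldehyde far faster than the doubly shielded cyclobutanone and forms the C8–C9 bond, and the new carbinol centre (an epimer mixture) is erased in step 16.

Step 13
Reactants: 21 (1S,4R,5R,7R)-7-(1-hydroxy-4-methyl-3-oxopent-4-en-1-yl)-4,7-dimethyl-2-methylidenebicyclo[3.1.1]heptan-6-one
Product: 22 (1S,4R,5R,7R)-4,7-dimethyl-2-methylidene-7-{4-methyl-3-oxo-1-[(triethylsilyl)oxy]pent-4-en-1-yl}bicyclo[3.1.1]heptan-6-one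
Conditions: Et3SiOTf, 2,6-lutidine, CH2Cl2, −78 °C
Reagents that add atoms: triethylsilyl trifluoromethanesulfonate, CC[Si](CC)(CC)OS(=O)(=O)C(F)(F)F
Why: Silylation removes the acidic OH and blocks retro-aldol and oxa-Michael pathways before the hydride step.

Step 14
Reactants: 22 (1S,4R,5R,7R)-4,7-dimethyl-2-methylidene-7-{4-methyl-3-oxo-1-[(triethylsilyl)oxy]pent-4-en-1-yl}bicyclo[3.1.1]heptan-6-one
Product: 24 5-hydroxy-1-methylidene-9-[(triethylsilyl)oxy]longipinan-7-one (C9 epimers), via copper enolate 23 (not isolated)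
Conditions: [(Ph3P)CuH]6 (0.4 equiv), toluene, −40 → 0 °C; aq. NH4Cl
Reagents that add atoms: none
Why: Reductive aldol cyclisation; conjugate hydride delivery gives the C6 enolate regiospecifically, and the tether from C10 forces attack on the cyclobutanone from the face anti to the C1–C3 bridge, closing the seven-membered ring with C6 on the required face and the C5 hydroxyl syn to that bridge.

Step 15
Reactants: 24 5-hydroxy-1-methylidene-9-[(triethylsilyl)oxy]longipinan-7-one
Product: 25 5,9-dihydroxy-1-methylidenelongipinan-7-one (C9 epimers)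
Conditions: HF·pyridine, pyridine, THF, 0 °C
Reagents that add atoms: none
Why: Mild fluoride desilylation frees the C9 hydroxyl without base, so neither β-hydroxy ketone undergoes retro-aldol cleavage.

Step 16
Reactants: 25 5,9-dihydroxy-1-methylidenelongipinan-7-one
Product: 27 5-hydroxy-1-methylidenelongipin-8-en-7-one, via C9 mesylate 26 (not isolated)
Conditions: MsCl, Et3N, CH2Cl2, 0 °C; then DBU, rt
Reagents that add atoms: none
Why: Selective mesylation of the secondary alcohol and E1cB β-elimination give the ring enone (necessarily cis) from both C9 epimers, while the hindered tertiary C5 alcohol does not react.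

Step 17
Reactants: 27 5-hydroxy-1-methylidenelongipin-8-en-7-one
Product: 28 1,5-dihydroxy-1-(hydroxymethyl)longipin-8-en-7-one (C1 carbinol configuration not assigned; it is destroyed in step 26)
Conditions: OsO4 (2 mol%), NMO (1.1 equiv), acetone/H2O, 0 °C → rt
Reagents that add atoms: osmium tetroxide, O=[Os](=O)(=O)=O; 4-methylmorpholine N-oxide, C[N+]1([O-])CCOCC1; water, O
Why: Upjohn dihydroxylation is chemoselective for the electron-rich exocyclic alkene over the hindered, electron-poor enone and masks the future C1 ketone as a diol.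

Step 18
Reactants: 28 1,5-dihydroxy-1-(hydroxymethyl)longipin-8-en-7-one
Product: 29 acetonide of 28 (spiro-2,2-dimethyl-1,3-dioxolane at C1; C5 hydroxyl free)
Conditions: 2,2-dimethoxypropane, PPTS (cat.), CH2Cl2, rt
Reagents that add atoms: 2,2-dimethoxypropane, COC(C)(C)OC
Why: Acetonide formation takes the 1,2-diol only, since the tertiary C5 hydroxyl cannot form a stable six-membered acetal.

Step 19
Reactants: 29 acetonide of 28
Product: 30 (7R)-5,7-dihydroxylongipin-8-ene C1 spiro-acetonide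
Conditions: (S)-Me-CBS oxazaborolidine [(S)-1-methyl-3,3-diphenyltetrahydro-1H,3H-pyrrolo[1,2-c][1,3,2]oxazaborole] (0.5 equiv), catecholborane, toluene, −78 → −40 °C
Reagents that add atoms: none
Why: Corey–Bakshi–Shibata reduction; with the quaternary C6 as the large group and the ring vinyl as the small group the (S)-catalyst delivers hydride to give the (7R)-allylic alcohol, overriding the nearly unbiased ring faces.

Step 20
Reactants: 30 (7R)-5,7-dihydroxylongipin-8-ene C1 spiro-acetonide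
Product: 31 (7R)-7-[(tert-butyldimethylsilyl)oxy]-5-hydroxylongipin-8-ene C1 spiro-acetonide
Conditions: t-BuMe2SiOTf, 2,6-lutidine, CH2Cl2, −78 → 0 °C
Reagents that add atoms: tert-butyldimethylsilyl trifluoromethanesulfonate, CC(C)(C)[Si](C)(C)OS(=O)(=O)C(F)(F)F
Why: Selective silylation of the secondary allylic alcohol; the tertiary C5 alcohol is too hindered to react.

Step 21
Reactants: 31 (7R)-7-[(tert-butyldimethylsilyl)oxy]-5-hydroxylongipin-8-ene C1 spiro-acetonide
Product: 33 O-(C5) S-methyl dithiocarbonate of 31, via potassium xanthate 32 (not isolated)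
Conditions: KN(SiMe3)2, THF, −78 → 0 °C; CS2; MeI
Reagents that add atoms: carbon disulfide, S=C=S; iodomethane, CI
Why: Xanthate formation through the potassium alkoxide; the small CS2 reaches the hindered oxygen, there is no carbonyl left for retro-aldol, and Chugaev elimination is impossible because the only β-hydrogens are at bridgeheads.

Step 22
Reactants: 33 O-(C5) S-methyl dithiocarbonate of 31
Product: 34 (7R)-7-[(tert-butyldimethylsilyl)oxy]longipin-8-ene C1 spiro-acetonide
Conditions: Bu3SnH, AIBN, toluene, 100 °C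
Reagents that add atoms: none
Why: Barton–McCombie deoxygenation; the C5 radical is held in the seven-membered ring, so hydrogen can only be delivered from the open face and C5–H ends up syn to the C1–C3 bridge as in the target.

Step 23
Reactants: 34 (7R)-7-[(tert-butyldimethylsilyl)oxy]longipin-8-ene C1 spiro-acetonide
Product: 35 7-[(tert-butyldimethylsilyl)oxy]longipinane-8,9-diol C1 spiro-acetonide (O8 and O9 cis to each other, trans to O7)
Conditions: OsO4 (10 mol%), NMO, acetone/t-BuOH/H2O, rt → 40 °C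
Reagents that add atoms: osmium tetroxide, O=[Os](=O)(=O)=O; 4-methylmorpholine N-oxide, C[N+]1([O-])CCOCC1; water, O
Why: Upjohn syn-dihydroxylation of the only remaining alkene from the face anti to the bulky allylic silyloxy group (Kishi's rule) sets C8 and C9.

Step 24
Reactants: 35 7-[(tert-butyldimethylsilyl)oxy]longipinane-8,9-diol C1 spiro-acetonide; 36 angelic acid
Product: 38 8,9-bis(angeloyloxy)-7-[(tert-butyldimethylsilyl)oxy]longipinane C1 spiro-acetonide, via mixed anhydride 37 (not isolated)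
Conditions: 36 (5 equiv), 2,4,6-trichlorobenzoyl chloride (5 equiv), Et3N, toluene, rt, 2 h; then 35, 80 °C, 24–48 h
Reagents that add atoms: angelic acid (second equivalent), C/C=C(/C)C(=O)O
Why: Yamaguchi-type double esterification in which each of the two hydroxyls takes one angeloyl group from the angelic 2,4,6-trichlorobenzoic anhydride (two equivalents of 36 are consumed, the rest is excess), run without DMAP to avoid Z → E isomerisation to tiglate.

Step 25
Reactants: 38 8,9-bis(angeloyloxy)-7-[(tert-butyldimethylsilyl)oxy]longipinane C1 spiro-acetonide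
Product: 39 8,9-bis(angeloyloxy)-1-(hydroxymethyl)longipinane-1,7-diol
Conditions: 48% aq. HF, MeCN, 0 °C → rt
Reagents that add atoms: none
Why: Acidic fluoride cleaves the silyl ether and hydrolyses the terminal acetonide in one global deprotection, leaving the angelates intact.

Step 26
Reactants: 39 8,9-bis(angeloyloxy)-1-(hydroxymethyl)longipinane-1,7-diol
Product: 40 (3R,4S,5S,7S,8R,9S,10R,11R)-8,9-bis(angeloyloxy)-7-hydroxylongipinan-1-one (CNP0344448.1)
Conditions: NaIO4, THF/H2O, 0 °C → rt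
Reagents that add atoms: none
Why: Malaprade glycol cleavage of the only free 1,2-diol releases the C1 ketone; the C7 hydroxyl has no free vicinal partner and the esters are inert.

## Compound list

1 | (S)-4-benzyl-3-propanoyl-1,3-oxazolidin-2-one | CCC(=O)N1[C@@H](Cc2ccccc2)COC1=O | starting material
2 | 3-bromoprop-1-yne | C#CCBr | starting material
3 | sodium Z-enolate of 1 | C/C=C(\O[Na])N1[C@@H](Cc2ccccc2)COC1=O | intermediate
4 | (S)-4-benzyl-3-[(2R)-2-methylpent-4-ynoyl]-1,3-oxazolidin-2-one | C#CC[C@@H](C)C(=O)N1[C@@H](Cc2ccccc2)COC1=O | intermediate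
5 | (2R)-2-methylpent-4-yn-1-ol | C#CC[C@@H](C)CO | intermediate
6 | ethyl 2-(triphenyl-λ5-phosphanylidene)propanoate | CCOC(=O)C(C)=P(c1ccccc1)(c1ccccc1)c1ccccc1 | starting material
7 | (2R)-2-methylpent-4-ynal | C#CC[C@@H](C)C=O | intermediate
8 | ethyl (2E,4R)-2,4-dimethylhept-2-en-6-ynoate | C#CC[C@@H](C)/C=C(\C)C(=O)OCC | intermediate
9 | (2E,4R)-2,4-dimethylhept-2-en-6-yn-1-ol | C#CC[C@@H](C)/C=C(\C)CO | intermediate
10 | tert-butyl{[(2E,4R)-2,4-dimethylhept-2-en-6-yn-1-yl]oxy}diphenylsilane | C#CC[C@@H](C)/C=C(\C)CO[Si](c1ccccc1)(c1ccccc1)C(C)(C)C | intermediate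
11 | {(1E,4R,5E)-7-[(tert-butyldiphenylsilyl)oxy]-2,4,6-trimethylhepta-1,5-dien-1-yl}dimethylalumane | C[Al](C)/C=C(\C)C[C@@H](C)/C=C(\C)CO[Si](c1ccccc1)(c1ccccc1)C(C)(C)C | intermediate
12 | ethyl (2E,5R,6E)-8-[(tert-butyldiphenylsilyl)oxy]-3,5,7-trimethylocta-2,6-dienoate | CCOC(=O)/C=C(\C)C[C@@H](C)/C=C(\C)CO[Si](c1ccccc1)(c1ccccc1)C(C)(C)C | intermediate
13 | (2E,5R,6E)-8-[(tert-butyldiphenylsilyl)oxy]-3,5,7-trimethylocta-2,6-dienoic acid | OC(=O)/C=C(\C)C[C@@H](C)/C=C(\C)CO[Si](c1ccccc1)(c1ccccc1)C(C)(C)C | intermediate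
14 | (2E,5R,6E)-8-[(tert-butyldiphenylsilyl)oxy]-3,5,7-trimethylocta-2,6-dienoyl chloride | ClC(=O)/C=C(\C)C[C@@H](C)/C=C(\C)CO[Si](c1ccccc1)(c1ccccc1)C(C)(C)C | intermediate
15 | (5R,6E)-8-[(tert-butyldiphenylsilyl)oxy]-5,7-dimethyl-3-methylideneocta-1,6-dien-1-one (vinylketene) | O=C=CC(=C)C[C@@H](C)/C=C(\C)CO[Si](c1ccccc1)(c1ccccc1)C(C)(C)C | intermediate
16 | (1S,4R,5R,7R)-7-{[(tert-butyldiphenylsilyl)oxy]methyl}-4,7-dimethyl-2-methylidenebicyclo[3.1.1]heptan-6-one | O=C1[C@@H]2[C@H](C)CC(=C)[C@H]1[C@]2(C)CO[Si](c1ccccc1)(c1ccccc1)C(C)(C)C | intermediate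
17 | (1S,4R,5R,7R)-7-(hydroxymethyl)-4,7-dimethyl-2-methylidenebicyclo[3.1.1]heptan-6-one | O=C1[C@@H]2[C@H](C)CC(=C)[C@H]1[C@]2(C)CO | intermediate
18 | (1S,4R,5R,7R)-7-formyl-4,7-dimethyl-2-methylidenebicyclo[3.1.1]heptan-6-one | O=C1[C@@H]2[C@H](C)CC(=C)[C@H]1[C@]2(C)C=O | intermediate
19 | 3-methylbut-3-en-2-one | CC(=O)C(C)=C | starting material
20 | lithium 3-methylbuta-1,3-dien-2-olate | [Li]OC(=C)C(C)=C | intermediate
21 | (1S,4R,5R,7R)-7-(1-hydroxy-4-methyl-3-oxopent-4-en-1-yl)-4,7-dimethyl-2-methylidenebicyclo[3.1.1]heptan-6-one (carbinol epimers) | O=C1[C@@H]2[C@H](C)CC(=C)[C@H]1[C@]2(C)C(O)CC(=O)C(C)=C | intermediate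
22 | triethylsilyl ether of 21 | O=C1[C@@H]2[C@H](C)CC(=C)[C@H]1[C@]2(C)C(O[Si](CC)(CC)CC)CC(=O)C(C)=C | intermediate
23 | copper enolate from 22 (phosphine-ligated) | O=C1[C@@H]2[C@H](C)CC(=C)[C@H]1[C@]2(C)C(O[Si](CC)(CC)CC)CC(O[Cu])=C(C)C | intermediate
24 | 5-hydroxy-1-methylidene-9-[(triethylsilyl)oxy]longipinan-7-one (C9 epimers) | CC[Si](CC)(CC)OC1CC(=O)C(C)(C)[C@@]2(O)[C@@H]3[C@H](C)CC(=C)[C@H]2[C@]13C | intermediate
25 | 5,9-dihydroxy-1-methylidenelongipinan-7-one (C9 epimers) | OC1CC(=O)C(C)(C)[C@@]2(O)[C@@H]3[C@H](C)CC(=C)[C@H]2[C@]13C | intermediate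
26 | C9 methanesulfonate of 25 | CS(=O)(=O)OC1CC(=O)C(C)(C)[C@@]2(O)[C@@H]3[C@H](C)CC(=C)[C@H]2[C@]13C | intermediate
27 | 5-hydroxy-1-methylidenelongipin-8-en-7-one | C1=CC(=O)C(C)(C)[C@@]2(O)[C@@H]3[C@H](C)CC(=C)[C@H]2[C@]13C | intermediate
28 | 1,5-dihydroxy-1-(hydroxymethyl)longipin-8-en-7-one | C1=CC(=O)C(C)(C)[C@@]2(O)[C@@H]3[C@H](C)CC(O)(CO)[C@H]2[C@]13C | intermediate
29 | acetonide of 28 (spiro-dioxolane at C1) | C1=CC(=O)C(C)(C)[C@@]2(O)[C@@H]3[C@H](C)CC4(COC(C)(C)O4)[C@H]2[C@]13C | intermediate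
30 | (7R)-5,7-dihydroxylongipin-8-ene C1 spiro-acetonide | C1=C[C@@H](O)C(C)(C)[C@@]2(O)[C@@H]3[C@H](C)CC4(COC(C)(C)O4)[C@H]2[C@]13C | intermediate
31 | (7R)-7-[(tert-butyldimethylsilyl)oxy]-5-hydroxylongipin-8-ene C1 spiro-acetonide | C1=C[C@@H](O[Si](C)(C)C(C)(C)C)C(C)(C)[C@@]2(O)[C@@H]3[C@H](C)CC4(COC(C)(C)O4)[C@H]2[C@]13C | intermediate
32 | potassium O-(C5) dithiocarbonate of 31 | C1=C[C@@H](O[Si](C)(C)C(C)(C)C)C(C)(C)[C@@]2(OC(=S)[S-])[C@@H]3[C@H](C)CC4(COC(C)(C)O4)[C@H]2[C@]13C.[K+] | intermediate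
33 | O-(C5) S-methyl dithiocarbonate of 31 | C1=C[C@@H](O[Si](C)(C)C(C)(C)C)C(C)(C)[C@@]2(OC(=S)SC)[C@@H]3[C@H](C)CC4(COC(C)(C)O4)[C@H]2[C@]13C | intermediate
34 | (7R)-7-[(tert-butyldimethylsilyl)oxy]longipin-8-ene C1 spiro-acetonide | C1=C[C@@H](O[Si](C)(C)C(C)(C)C)C(C)(C)[C@H]2[C@@H]3[C@H](C)CC4(COC(C)(C)O4)[C@H]2[C@]13C | intermediate
35 | 7-[(tert-butyldimethylsilyl)oxy]longipinane-8,9-diol C1 spiro-acetonide | O[C@@H]1[C@H](O)[C@@H](O[Si](C)(C)C(C)(C)C)C(C)(C)[C@H]2[C@@H]3[C@H](C)CC4(COC(C)(C)O4)[C@H]2[C@]13C | intermediate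
36 | angelic acid, (2Z)-2-methylbut-2-enoic acid | C/C=C(/C)C(=O)O | starting material
37 | angelic 2,4,6-trichlorobenzoic anhydride | C/C=C(/C)C(=O)OC(=O)c1c(Cl)cc(Cl)cc1Cl | intermediate
38 | 8,9-bis(angeloyloxy)-7-[(tert-butyldimethylsilyl)oxy]longipinane C1 spiro-acetonide | C/C=C(/C)C(=O)O[C@@H]1[C@H](OC(=O)/C(C)=C\C)[C@@H](O[Si](C)(C)C(C)(C)C)C(C)(C)[C@H]2[C@@H]3[C@H](C)CC4(COC(C)(C)O4)[C@H]2[C@]13C | intermediate
39 | 8,9-bis(angeloyloxy)-1-(hydroxymethyl)longipinane-1,7-diol | C/C=C(/C)C(=O)O[C@@H]1[C@H](OC(=O)/C(C)=C\C)[C@@H](O)C(C)(C)[C@H]2[C@@H]3[C@H](C)CC(O)(CO)[C@H]2[C@]13C | intermediate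
40 | (3R,4S,5S,7S,8R,9S,10R,11R)-8,9-bis(angeloyloxy)-7-hydroxylongipinan-1-one (CNP0344448.1) | C/C=C(/C)C(=O)O[C@@H]1[C@@H](O)C(C)(C)[C@H]2[C@@H]3[C@H](C)CC(=O)[C@H]2[C@]3(C)[C@@H]1OC(=O)/C(C)=C\C | target

## Step count and risks

Total step count: 26. Longest linear sequence: 26 steps (1 → 40); compounds 2, 6, 19 and 36 are bought.

The three steps most likely to fail:

Step 14, the reductive aldol closure of the seven-membered ring onto the hindered cyclobutanone. The fallback sets out from alcohol 17 and comes back at enone 27, and it builds the C5–C6 bond through an ester tether instead. Alcohol 17 is acylated with 2-bromo-2-methylpropanoyl bromide and pyridine to give the bromo ester F1. SmI2 in THF at −78 °C then triggers an intramolecular Reformatsky reaction onto the cyclobutanone and gives the seven-membered hydroxy lactone F2, again with C6 delivered from the face anti to the C1–C3 bridge. One equivalent of MeLi at −78 °C opens the hindered lactone to the methyl ketone diol F3, Dess–Martin oxidation of the primary alcohol gives the keto aldehyde F4, and an intramolecular aldol condensation (KOH, MeOH) closes the carbocycle to enone 27.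

Step 22 (with its xanthate from step 21), the deoxygenation of the very hindered tertiary C5 alcohol. The fallback sets out from 31 and comes back at 34 and replaces the Bu3SnH chain reaction by a photoredox fragmentation. Compound 31 is acylated with methyl chlorooxoacetate (Et3N, DMAP) to the methyl oxalate F5, which CsOH in THF/H2O converts into the caesium oxalate F6. Irradiation with blue light in the presence of [Ir{dF(CF3)ppy}2(dtbbpy)]PF6 and methyl thioglycolate as hydrogen-atom donor (DME/DMF) expels two molecules of CO2 and reduces the ring-held C5 radical from the open face to give 34.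

Step 24, the double angeloylation of the hindered cis-diol without isomerisation to tiglate. The fallback sets out from diol 35 and comes back at 38 and builds the Z-alkenes after the ester bonds. Diol 35 is esterified with two equivalents of 2-[bis(2,2,2-trifluoroethoxy)phosphoryl]propanoic acid (DCC, DMAP) to the bis(phosphonate) F7. A double Still–Gennari olefination with acetaldehyde (KN(SiMe3)2, 18-crown-6, THF, −78 °C) then gives the two (Z)-2-methylbut-2-enoates of 38.

## Further compounds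

F1 | step 14 | [(1S,4R,5R,7R)-4,7-dimethyl-2-methylidene-6-oxobicyclo[3.1.1]heptan-7-yl]methyl 2-bromo-2-methylpropanoate | O=C1[C@@H]2[C@H](C)CC(=C)[C@H]1[C@]2(C)COC(=O)C(C)(C)Br
F2 | step 14 | 5-hydroxy-1-methylidene-8-oxalongipinan-7-one (seven-membered hydroxy lactone) | C1OC(=O)C(C)(C)[C@@]2(O)[C@@H]3[C@H](C)CC(=C)[C@H]2[C@]13C
F3 | step 14 | 3-[6-hydroxy-7-(hydroxymethyl)-4,7-dimethyl-2-methylidenebicyclo[3.1.1]heptan-6-yl]-3-methylbutan-2-one | CC(=O)C(C)(C)[C@@]1(O)[C@@H]2[C@H](C)CC(=C)[C@H]1[C@]2(C)CO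
F4 | step 14 | 6-hydroxy-4,7-dimethyl-6-(2-methyl-3-oxobutan-2-yl)-2-methylidenebicyclo[3.1.1]heptane-7-carbaldehyde | CC(=O)C(C)(C)[C@@]1(O)[C@@H]2[C@H](C)CC(=C)[C@H]1[C@]2(C)C=O
F5 | step 22 | C5 methyl oxalate of 31 | C1=C[C@@H](O[Si](C)(C)C(C)(C)C)C(C)(C)[C@@]2(OC(=O)C(=O)OC)[C@@H]3[C@H](C)CC4(COC(C)(C)O4)[C@H]2[C@]13C
F6 | step 22 | caesium C5 oxalate of 31 | C1=C[C@@H](O[Si](C)(C)C(C)(C)C)C(C)(C)[C@@]2(OC(=O)C(=O)[O-])[C@@H]3[C@H](C)CC4(COC(C)(C)O4)[C@H]2[C@]13C.[Cs+]
F7 | step 24 | 8,9-bis{2-[bis(2,2,2-trifluoroethoxy)phosphoryl]propanoate} of 35 | CC(C(=O)O[C@@H]1[C@H](OC(=O)C(C)P(=O)(OCC(F)(F)F)OCC(F)(F)F)[C@@H](O[Si](C)(C)C(C)(C)C)C(C)(C)[C@H]2[C@@H]3[C@H](C)CC4(COC(C)(C)O4)[C@H]2[C@]13C)P(=O)(OCC(F)(F)F)OCC(F)(F)F
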